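## Retrosynthetic overview
1. C2–C1′ is cut first. The chromone acts as its C2 anion, a β-acylvinyl anion (d3 synthon), although C2 is by nature the Michael-acceptor carbon. The partner is the electrophilic C–Br carbon of 4-bromocatechol, whose OH groups are masked only transiently as TMS ethers.
2. 5,6,7,8-Tetramethoxychromone comes from the o-hydroxyacetophenone plus a one-carbon amide acetal (forms C2–C3 and O1–C2).
3. 2-Hydroxy-3,4,5,6-tetramethoxyacetophenone comes from Cu-catalysed methoxylation of the aryl bromide, which comes from ring bromination, which follows C-acetylation of 3,4,5-trimethoxyphenol.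
4. Ring order: the A ring is bought and fully substituted first, the pyranone C ring is closed in step 4, and the bought B ring is attached last in step 5.

Assumption: the target is a planar flavone with no stereocentre or chiral axis. It is achiral and needs no enantiocontrol. The only stereodescriptor in the route is the E geometry of the transient enaminone 5.

## Route

Step 1
Reactants: 1 3,4,5-trimethoxyphenol
Product: 2 1-(6-hydroxy-2,3,4-trimethoxyphenyl)ethan-1-one
Conditions: AcOH, BF3·OEt2, 85 °C, 3 h; then H2O
Reagents that add atoms: acetic acid, CC(=O)O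
Why: This is a BF3-promoted Friedel–Crafts C-acylation (Fries-type, ortho to OH) in which the two free ring positions of 1 are equivalent, so one regioisomer forms, and chelation of the new o-hydroxyketone stops a second acylation.

Step 2
Reactants: 2 1-(6-hydroxy-2,3,4-trimethoxyphenyl)ethan-1-one
Product: 3 1-(3-bromo-2-hydroxy-4,5,6-trimethoxyphenyl)ethan-1-one
Conditions: NBS (1.05 equiv), dry CH2Cl2, 0 °C → rt
Reagents that add atoms: N-bromosuccinimide, O=C1CCC(=O)N1Br
Why: This is an electrophilic aromatic bromination (SEAr) at the single remaining ring C–H, which is ortho to the phenol and para to a methoxy group and so reacts much faster than the hydrogen-bonded acetyl group, while exclusion of water suppresses oxidation to a quinone.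

Step 3
Reactants: 3 1-(3-bromo-2-hydroxy-4,5,6-trimethoxyphenyl)ethan-1-one
Product: 4 1-(2-hydroxy-3,4,5,6-tetramethoxyphenyl)ethan-1-one
Conditions: NaOMe (6 equiv, 25% in MeOH), CuBr (20 mol %), DMF, 110 °C, N2; then 1 M HCl
Reagents that add atoms: sodium methoxide, C[O-].[Na+]
Why: This is an Ullmann-type Cu(I)-catalysed methoxylation of an o-bromophenoxide, the situation known from the conversion of 5-bromovanillin into syringaldehyde, and the doubly ortho-substituted ketone next to a phenoxide is too hindered and too deactivated to self-condense.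

Step 4
Reactants: 4 1-(2-hydroxy-3,4,5,6-tetramethoxyphenyl)ethan-1-one
Product: 6 5,6,7,8-tetramethoxy-4H-chromen-4-one, via E-enaminone 5 (not isolated)
Conditions: DMF-DMA (3 equiv), toluene, 100 °C, 3 h, concentrate; then 2 M HCl, CH2Cl2, 40 °C
Reagents that add atoms: N,N-dimethylformamide dimethyl acetal, COC(OC)N(C)C
Why: Amide-acetal condensation at the acetyl CH3 gives the E-enaminone, and acid then triggers phenol addition and elimination of dimethylamine (enaminone chromone synthesis), which closes the pyranone ring with C2–H left free under conditions too mild to cleave the aryl methyl ethers.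

Step 5
Reactants: 6 5,6,7,8-tetramethoxy-4H-chromen-4-one; 7 4-bromobenzene-1,2-diol (4-bromocatechol)
Product: 11 2-(3,4-dihydroxyphenyl)-5,6,7,8-tetramethoxy-4H-chromen-4-one, via bis-TMS ether 8 (not isolated), via chromon-2-ylzinc chloride 9 (not isolated), via bis-TMS flavone 10 (not isolated)
Conditions: (a) 7, HMDS (1.2 equiv), neat, 80 °C, then vacuum, take up in THF; (b) 6, MgCl2 (2 equiv), TMPZnCl·LiCl (1.3 equiv), THF, −10 → 25 °C, 1 h; (c) combine a and b, Pd(OAc)2 (2 mol %), SPhos (4 mol %), THF, 50 °C; (d) 1 M HCl, THF, 25 °C, 30 min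
Reagents that add atoms: none
Why: In this Lewis-acid-triggered TMP-zincation and Negishi cross-coupling, Mg2+ held in the 5-OMe/C4=O pocket blocks carbonyl-directed metalation at C3 and acidifies C2–H, so the hindered zinc amide turns the natural acceptor carbon C2 into a covalent β-acylvinyl anion (d3, an sp2 homoenolate type) that does not ring-open, Pd/SPhos joins it to the equally electrophilic C–Br carbon of the silylated bromocatechol, and the aryl TMS ethers fall off in dilute acid to give the free catechol without a separate deprotection or any new stereocentre.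

## Compound list
1 | 3,4,5-trimethoxyphenol | COc1cc(O)cc(OC)c1OC | starting material
2 | 1-(6-hydroxy-2,3,4-trimethoxyphenyl)ethan-1-one | CC(=O)c1c(O)cc(OC)c(OC)c1OC | intermediate
3 | 1-(3-bromo-2-hydroxy-4,5,6-trimethoxyphenyl)ethan-1-one | CC(=O)c1c(O)c(Br)c(OC)c(OC)c1OC | intermediate
4 | 1-(2-hydroxy-3,4,5,6-tetramethoxyphenyl)ethan-1-one | CC(=O)c1c(O)c(OC)c(OC)c(OC)c1OC | intermediate
5 | (E)-3-(dimethylamino)-1-(2-hydroxy-3,4,5,6-tetramethoxyphenyl)prop-2-en-1-one | CN(C)/C=C/C(=O)c1c(O)c(OC)c(OC)c(OC)c1OC | intermediate
6 | 5,6,7,8-tetramethoxy-4H-chromen-4-one | COc1c(OC)c(OC)c2c(=O)ccoc2c1OC | intermediate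
7 | 4-bromobenzene-1,2-diol | Oc1ccc(Br)cc1O | starting material
8 | 4-bromo-1,2-bis(trimethylsilyloxy)benzene | C[Si](C)(C)Oc1ccc(Br)cc1O[Si](C)(C)C | intermediate
9 | chloro(5,6,7,8-tetramethoxy-4-oxo-4H-chromen-2-yl)zinc | COc1c(OC)c(OC)c2c(=O)cc([Zn]Cl)oc2c1OC | intermediate
10 | 5,6,7,8-tetramethoxy-2-[3,4-bis(trimethylsilyloxy)phenyl]-4H-chromen-4-one | COc1c(OC)c(OC)c2c(=O)cc(-c3ccc(O[Si](C)(C)C)c(O[Si](C)(C)C)c3)oc2c1OC | intermediate
11 | 2-(3,4-dihydroxyphenyl)-5,6,7,8-tetramethoxy-4H-chromen-4-one | COc1c(OC)c(OC)c2c(=O)cc(-c3ccc(O)c(O)c3)oc2c1OC | target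

## Step count and risks
Total steps: 5. Longest linear sequence: 5 (1 → 2 → 3 → 4 → 6 → 11).

**Step 5 is the most likely to fail.**
- The C2/C3 ratio of the zincation is untested on a chromone that carries a 5-OMe group. An aliquot quenched with I2 or D2O before the palladium is added shows this ratio.
- The electron-poor alkenylzinc may transmetalate slowly.
- The TMS ethers may not last at 50 °C.

The fallback sets out from 6 and comes back at 11. It gives up the metalated chromone and uses 6 in its natural role as an acceptor. A Pd(II)-catalysed oxidative conjugate arylation of boron-Heck type (Pd(TFA)2, DDQ/O2, DMSO–AcOH) with commercial 3,4-bis(benzyloxy)phenylboronic acid gives 2-[3,4-bis(benzyloxy)phenyl]-5,6,7,8-tetramethoxy-4H-chromen-4-one F1. Hydrogenolysis of its benzyl ethers (H2 1 atm, Pd/C, EtOAc–MeOH, stopped after two equivalents so that C2=C3 is kept) gives 11.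

**Step 3 is second.** Hydrodebromination back to 2 or base-induced condensation of the ketone could compete at 110 °C. The fallback sets out from 2, skips 3, and comes back at 4. It builds the C–O bond by oxidation instead of cross-coupling.
- Duff formylation (HMTA, TFA, 80 °C; then aq. HCl) at the only free ring position gives 3-acetyl-2-hydroxy-4,5,6-trimethoxybenzaldehyde F2.
- An acidic Dakin oxidation (30% H2O2, H3BO3, cat. H2SO4, THF) converts the formyl group into OH and gives 1-(2,3-dihydroxy-4,5,6-trimethoxyphenyl)ethan-1-one F3.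
- MeI (1.0 equiv) with K2CO3 in acetone methylates only the 3-OH, because the 2-OH is chelated to the ketone. This gives 4.

**Step 4 is third.** DMF-DMA may O-methylate the phenol, or the crowded, twisted ketone may condense slowly. The fallback sets out from 4 and comes back at 6. It replaces the amide acetal by an enolate acylation. A crossed Claisen formylation (HCO2Et, NaH, THF, 0 °C → rt) gives, after quench, the cyclic hemiacetal 2-hydroxy-5,6,7,8-tetramethoxychroman-4-one F4, which is racemic with a labile centre at C2. Dehydration with cat. p-TsOH in warm toluene gives 6.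

## Further compounds
F1 | step 5 | 2-[3,4-bis(benzyloxy)phenyl]-5,6,7,8-tetramethoxy-4H-chromen-4-one | COc1c(OC)c(OC)c2c(=O)cc(-c3ccc(OCc4ccccc4)c(OCc4ccccc4)c3)oc2c1OC
F2 | step 3 | 3-acetyl-2-hydroxy-4,5,6-trimethoxybenzaldehyde | CC(=O)c1c(O)c(C=O)c(OC)c(OC)c1OC
F3 | step 3 | 1-(2,3-dihydroxy-4,5,6-trimethoxyphenyl)ethan-1-one | CC(=O)c1c(O)c(O)c(OC)c(OC)c1OC
F4 | step 4 | 2-hydroxy-5,6,7,8-tetramethoxychroman-4-one (racemic hemiacetal) | COc1c(OC)c(OC)c2C(=O)CC(O)Oc2c1OC
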